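(The runs were generated by integration for an exercise.)

A unit first: count the left-handed substrate in e-foldings, L, minus the logarithm of the share of its own charge still free. In this kinetic resolution, each proposed left-handed turnover and each catalyst death runs on partner times free catalyst, so partner cancels from their ratio and L grows in step with the share of catalyst spent. The L reached when the whole catalyst charge is spent is the **reach**, one dimensionless number.

common to all: free catalyst 0.23 mol%

| charge | left-handed substrate | right-handed substrate | partner | protic impurity | remark | time |
|---|---|---|---|---|---|---|
| zeta | 0.033 M | 0.033 M | 0.80 equiv | 0.66 mM | the very flask that is asked about, followed so far |  |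
| delta | 0.022 M | 0.022 M | 0.80 equiv | 0.66 mM | run made earlier |  |
| flask | 0.033 M | 0.033 M | 0.800 equiv | 0.660 mM |  | 2.5 d |

| run | time / h | left-handed product / % |
|---|---|---|
| zeta | 3.00 | 4.2 |
| zeta | 10.0 | 10.7 |
| zeta | 15.0 | 11.1 |
| zeta | 25.0 | 15.1 |
| zeta | 40.0 | 17.2 |
| zeta | 50.0 | 18.0 |
| delta | 2.00 | 2.2 |
| delta | 6.00 | 3.9 |
| delta | 10.0 | 4.7 |
| delta | 15.0 | 7.4 |
| delta | 25.0 | 9.5 |
| delta | 30.0 | 10.5 |

(each reading ± 0.5 percentage points)

- ash: change nothing and wait 5.0 d more
- oak: at 2.5 d add free catalyst, 100% of the amount charged, then wait 5.0 d
- larch: at 2.5 d take out 90% of the left-handed product then present, then wait 5.0 d
- alder: at 2.5 d add partner, 100% of the amount charged, then wait 5.0 d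

* left-handed product, in percent of the left-handed substrate and right-handed substrate together first charged, at 2.5 d
* the option that brings most further left-handed product ("none" if no option brings more than 2 percentage points) (ash / oak / larch / alder / none)
* left-handed product present, with what was taken out counted in, in percent of the left-handed substrate and right-handed substrate together first charged, after larch
* left-handed product present, with what was taken out counted in, in percent of the left-handed substrate and right-handed substrate together first charged, after alder

- free catalyst is single-handed; left-handed substrate and right-handed substrate are mirror images of each other, charged as a racemate, each of them at the stated concentration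
- what is taken out of left-handed product is counted as made
- steps that have been proposed: partner + free catalyst + right-handed substrate -> free catalyst + right-handed product; partner + free catalyst -> spent catalyst; partner + protic impurity -> quenched reagent; partner + free catalyst + left-handed substrate -> free catalyst + left-handed product
- additions bring no volume worth counting

Zeta is the flask itself, followed so far. Left-handed substrate is half the charge, so its free share is one minus twice the product fraction. If the catalyst decays at a steady rate, L at one time and at twice that time gives the reach:

early = 0.360 at 25.0 h, late = 0.446 at 50.0 h

reach = early × early / (early + early − late) = 0.474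

Is one number enough? The reach should follow catalyst concentration. The same reckoning on delta gives 0.303, so zeta stands 1.56 times higher, against 1.50 in concentration, within a scatter of 0.5 percentage points.

Reading off, still on steady decay: by 2.5 d the reckoned spent share is 96.7%, which gives 18.4% of left-handed product. The reckoned plateau is 18.9%, and ash, larch and alder are reckoned to end near it, a gain of 0.50 points, less than the 2 points. But the proposed catalyst death takes partner too, and partner falls as it is used, so steady decay is an assumption that may put this plateau low. Oak adds a second reach, with a ceiling of 30.6%, but the partner budget of 39.0% of the charge must pay for right-handed product too.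

The forecast gives 18.2%, 18.5% after larch, 18.6% after alder, and oak as best, since “fresh catalyst converts about a third of the remaining left substrate”.

The flask gives 18.7%, 21.2% after larch, 22.0% after alder, and oak as best, with a gain of 5.8 points.

    partner + free catalyst + right-handed substrate → free catalyst + right-handed product (k = 156 M⁻² min⁻¹)
    partner + free catalyst → spent catalyst (k = 0.0414 M⁻¹ min⁻¹)
    partner + protic impurity → quenched reagent (k = 2.13 M⁻¹ min⁻¹)
    partner + free catalyst + left-handed substrate → free catalyst + left-handed product (k = 316 M⁻² min⁻¹)

In the flask both product steps ran while partner and free catalyst stood together, the left-handed one with half its turnover behind it by 8.83 h; at 60.0 h the catalyst was 81.0% spent and 19.0% free, not the reckoned 96.7% spent, and ash and larch each added 2.5 points and alder 3.3 points, against the reckoned 0.50 points. The table gives a reach of 0.579, higher than the 0.474 from the zeta readings, and it puts the plateau at 22.0%; the flask holds 22.0% after 600 h. Scaled to the 0.39 mol% of the neighbouring flask, with 62.8% spent, it gives 54.0% of the left-handed substrate free, and that neighbour holds 54%.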